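**Retrosynthetic overview**

1. Target ⇐ its C11 TBS ether. The only ring, the dihydropyranone, is closed second-to-last by RCM of an acrylate onto one vinyl group of a (3S,4S)-divinyl-glycol diester; the acrylic acid side chain is added in the same pot by cross-metathesis of the other vinyl group.
2. Diester ⇐ ester bond between the mono-acrylate of C2-symmetric (3S,4S)-hexa-1,5-diene-3,4-diol (homotopic hydroxyls) and the side-chain dienoic acid.
3. Dienoic acid ⇐ key C6–C7 bond: enantioconvergent nickel-catalysed radical coupling of a racemic 6-bromo dienoate (pentadienyl radical) with a chiral alkylzinc; this sets C6 (R).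
4. Bromo dienoate ⇐ Wohl–Ziegler bromination of the dienoate made from (E)-2-methylpent-2-enal and a malonate half-ester; alkylzinc ⇐ (S)-hex-5-en-2-ol (C11 from the chiral pool).

Assumption: (3S,4S)-hexa-1,5-diene-3,4-diol and (S)-hex-5-en-2-ol are bought as single enantiomers; the hand of the pybox ligand in step 5 is assigned by analogy, and the mirror-image ligand is used if the sense proves opposite.

**Route**

Step 1
Reactants: 1 (E)-2-methylpent-2-enal; 2 monomethyl malonate (3-methoxy-3-oxopropanoic acid)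
Product: 3 methyl (2E,4E)-4-methylhepta-2,4-dienoate
Conditions: 2 (1.5 equiv), pyridine, piperidine (10 mol %), 90 °C, 6 h
Reagents that add atoms: none
Why: Doebner–Knoevenagel condensation of the malonic half-ester with the enal and decarboxylative elimination gives the thermodynamically favoured 2E enoate, while the E trisubstituted alkene of 1 is carried through unchanged; no stereocentre is formed.

Step 2
Reactants: 3 methyl (2E,4E)-4-methylhepta-2,4-dienoate
Product: 4 racemic methyl (2E,4E)-6-bromo-4-methylhepta-2,4-dienoate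
Conditions: NBS (1.05 equiv), AIBN (5 mol %), PhCF3, 80 °C, 2 h; used within a day
Reagents that add atoms: N-bromosuccinimide, O=C1CCC(=O)N1Br
Why: Wohl–Ziegler bromination, in which hydrogen abstraction is fastest at the secondary C6–H (it gives an ester-conjugated pentadienyl radical) and bromine transfer with allylic equilibration ends at the terminus that keeps the dienoate conjugated, as with sorbate esters; the C6 configuration is irrelevant because step 5 erases it.

Step 3
Reactants: 5 (S)-hex-5-en-2-ol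
Product: 6 (S)-tert-butyl(hex-5-en-2-yloxy)dimethylsilane
Conditions: TBSCl (1.2 equiv), imidazole (2 equiv), DMF, 0 °C to rt
Reagents that add atoms: tert-butyldimethylsilyl chloride, CC(C)(C)[Si](C)(C)Cl
Why: Standard silyl ether formation at oxygen, so the carbinol stereocentre (the future C11, S) is untouched.

Step 4
Reactants: 6 (S)-tert-butyl(hex-5-en-2-yloxy)dimethylsilane
Product: 8 (S)-[(6-bromohexan-2-yl)oxy](tert-butyl)dimethylsilane, via alkylzirconocene chloride 7 (not isolated)
Conditions: Cp2Zr(H)Cl (1.3 equiv), CH2Cl2, rt, 1 h; then NBS (1.3 equiv), 0 °C, 30 min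
Reagents that add atoms: N-bromosuccinimide, O=C1CCC(=O)N1Br; Cp2Zr(H)Cl, [H][Zr](Cl)(C1C=CC=C1)C1C=CC=C1 (zirconium stays only in intermediate 7)
Why: Hydrozirconation puts zirconium on the terminal carbon of the monosubstituted alkene, and electrophilic bromination of the C–Zr bond gives the primary bromide (hydrozirconation–halogenation) without touching the silyl ether or the stereocentre.

Step 5
Reactants: 8 (S)-[(6-bromohexan-2-yl)oxy](tert-butyl)dimethylsilane; 4 racemic methyl (2E,4E)-6-bromo-4-methylhepta-2,4-dienoate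
Product: 10 methyl (2E,4E,6R,11S)-11-[(tert-butyldimethylsilyl)oxy]-4,6-dimethyldodeca-2,4-dienoate, via alkylzinc bromide 9 (not isolated)
Conditions: Zn (1.5 equiv), I2 (5 mol %), DMA, 70 °C, 12 h; then 4 (1.0 equiv; 9 at 1.6 equiv), NiCl2·dme (5 mol %), (S,S)-2,6-bis(4-phenethyl-4,5-dihydrooxazol-2-yl)pyridine (5.5 mol %), NaCl (4 equiv), DMA/DMF 1:1, −10 °C, 24 h
Reagents that add atoms: zinc, [Zn] (zinc stays only in intermediate 9)
Why: Proposed new method: a vinylogous extension of the enantioconvergent nickel/pybox Negishi coupling of racemic secondary allylic chlorides with alkylzinc halides, in which monovalent nickel abstracts bromine from either enantiomer of 4 to give one planar, ester-conjugated pentadienyl radical that is captured by the chiral alkylnickel complex and reductively eliminates at C6 (the terminus that keeps the dienoate conjugated, as γ-halo enoates couple at the γ-carbon in the parent reaction), so the ligand alone sets C6 as R and the W-shaped radical keeps both alkenes E.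

Step 6
Reactants: 10 methyl (2E,4E,6R,11S)-11-[(tert-butyldimethylsilyl)oxy]-4,6-dimethyldodeca-2,4-dienoate
Product: 11 (2E,4E,6R,11S)-11-[(tert-butyldimethylsilyl)oxy]-4,6-dimethyldodeca-2,4-dienoic acid
Conditions: LiOH·H2O (3 equiv), THF/MeOH/H2O 3:1:1, rt, 6 h; then 1 M HCl to pH 4, 0 °C
Reagents that add atoms: lithium hydroxide, [Li+].[OH-]
Why: Saponification of the methyl ester; the C6–H is not acidic enough to epimerise under these conditions, and the secondary TBS ether survives mild hydroxide and brief pH 4.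

Step 7
Reactants: 12 (3S,4S)-hexa-1,5-diene-3,4-diol; 13 acryloyl chloride
Product: 14 (3S,4S)-4-hydroxyhexa-1,5-dien-3-yl prop-2-enoate
Conditions: 12 (3 equiv), 13 (1 equiv), Et3N (1.1 equiv), CH2Cl2, −78 to −30 °C; excess 12 recovered
Reagents that add atoms: none
Why: The two hydroxyls of the C2-symmetric diol are homotopic, so mono-acylation gives a single compound, acyl migration is degenerate, and excess diol suppresses the diacrylate; acylation at oxygen leaves both stereocentres intact.

Step 8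
Reactants: 11 (2E,4E,6R,11S)-11-[(tert-butyldimethylsilyl)oxy]-4,6-dimethyldodeca-2,4-dienoic acid; 14 (3S,4S)-4-hydroxyhexa-1,5-dien-3-yl prop-2-enoate
Product: 15 (3S,4S)-4-(acryloyloxy)hexa-1,5-dien-3-yl (2E,4E,6R,11S)-11-[(tert-butyldimethylsilyl)oxy]-4,6-dimethyldodeca-2,4-dienoate
Conditions: 14 (1.3 equiv), DIC (1.5 equiv), DMAP (0.3 equiv), CH2Cl2, 0 °C to rt, 12 h
Reagents that add atoms: none
Why: Steglich esterification of the only free hydroxyl; the C–O bond of the carbinol is not broken, so its configuration is retained.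

Step 9
Reactants: 15 (3S,4S)-4-(acryloyloxy)hexa-1,5-dien-3-yl (2E,4E,6R,11S)-11-[(tert-butyldimethylsilyl)oxy]-4,6-dimethyldodeca-2,4-dienoate; 16 acrylic acid
Product: 18 (E)-3-[(2S,3S)-3-{[(2E,4E,6R,11S)-11-[(tert-butyldimethylsilyl)oxy]-4,6-dimethyldodeca-2,4-dienoyl]oxy}-6-oxo-3,6-dihydro-2H-pyran-2-yl]prop-2-enoic acid, via 6-vinyl dihydropyranone 17 (not isolated)
Conditions: second-generation Hoveyda–Grubbs catalyst RuCl2(H2IMes)(=CH-C6H4-2-OiPr) (5 mol %), CH2Cl2 (0.01 M), 40 °C, 4 h; then 16 (10 equiv), further catalyst (5 mol %), concentrated to 0.1 M, 40 °C, 16 h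
Reagents that add atoms: none
Why: Ring-closing metathesis of the acrylate with the vinyl group on the neighbouring carbinol carbon closes the six-membered unsaturated lactone in preference to the strained butenolide, and the remaining vinyl group then undergoes E-selective cross-metathesis with acrylic acid; the cis 5,6-relationship comes directly from the (3S,4S)-diol, and the conjugated trisubstituted dienoate is inert.

Step 10
Reactants: 18 (E)-3-[(2S,3S)-3-{[(2E,4E,6R,11S)-11-[(tert-butyldimethylsilyl)oxy]-4,6-dimethyldodeca-2,4-dienoyl]oxy}-6-oxo-3,6-dihydro-2H-pyran-2-yl]prop-2-enoic acid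
Product: 19 (E)-3-[(2S,3S)-3-{[(2E,4E,6R,11S)-11-hydroxy-4,6-dimethyldodeca-2,4-dienoyl]oxy}-6-oxo-3,6-dihydro-2H-pyran-2-yl]prop-2-enoic acid (CNP0107712.2)
Conditions: HF·pyridine, THF/pyridine, 0 °C to rt, 8 h
Reagents that add atoms: none
Why: Desilylation with buffered HF is non-basic, which avoids base-induced elimination or ring opening of the 5-acyloxy lactone, and no stereocentre is involved.

**Compound list**

1 | (E)-2-methylpent-2-enal | CC/C=C(\C)C=O | starting material
2 | monomethyl malonate (3-methoxy-3-oxopropanoic acid) | COC(=O)CC(=O)O | starting material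
3 | methyl (2E,4E)-4-methylhepta-2,4-dienoate | CC/C=C(C)/C=C/C(=O)OC | intermediate
4 | racemic methyl (2E,4E)-6-bromo-4-methylhepta-2,4-dienoate | CC(Br)/C=C(C)/C=C/C(=O)OC | intermediate
5 | (S)-hex-5-en-2-ol | C=CCC[C@H](C)O | starting material
6 | (S)-tert-butyl(hex-5-en-2-yloxy)dimethylsilane | C=CCC[C@H](C)O[Si](C)(C)C(C)(C)C | intermediate
7 | chloro{(5S)-5-[(tert-butyldimethylsilyl)oxy]hexyl}zirconocene (not isolated; cyclopentadienyl rings drawn σ-bound) | Cl[Zr](CCCC[C@H](C)O[Si](C)(C)C(C)(C)C)(C1C=CC=C1)C1C=CC=C1 | intermediate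
8 | (S)-[(6-bromohexan-2-yl)oxy](tert-butyl)dimethylsilane | BrCCCC[C@H](C)O[Si](C)(C)C(C)(C)C | intermediate
9 | {(5S)-5-[(tert-butyldimethylsilyl)oxy]hexyl}zinc bromide (not isolated) | Br[Zn]CCCC[C@H](C)O[Si](C)(C)C(C)(C)C | intermediate
10 | methyl (2E,4E,6R,11S)-11-[(tert-butyldimethylsilyl)oxy]-4,6-dimethyldodeca-2,4-dienoate | CC(/C=C/C(=O)OC)=C\[C@H](C)CCCC[C@H](C)O[Si](C)(C)C(C)(C)C | intermediate
11 | (2E,4E,6R,11S)-11-[(tert-butyldimethylsilyl)oxy]-4,6-dimethyldodeca-2,4-dienoic acid | CC(/C=C/C(=O)O)=C\[C@H](C)CCCC[C@H](C)O[Si](C)(C)C(C)(C)C | intermediate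
12 | (3S,4S)-hexa-1,5-diene-3,4-diol | C=C[C@H](O)[C@@H](O)C=C | starting material
13 | acryloyl chloride | C=CC(=O)Cl | starting material
14 | (3S,4S)-4-hydroxyhexa-1,5-dien-3-yl prop-2-enoate | C=C[C@H](O)[C@@H](OC(=O)C=C)C=C | intermediate
15 | (3S,4S)-4-(acryloyloxy)hexa-1,5-dien-3-yl (2E,4E,6R,11S)-11-[(tert-butyldimethylsilyl)oxy]-4,6-dimethyldodeca-2,4-dienoate | CC(/C=C/C(=O)O[C@@H](C=C)[C@@H](OC(=O)C=C)C=C)=C\[C@H](C)CCCC[C@H](C)O[Si](C)(C)C(C)(C)C | intermediate
16 | acrylic acid | C=CC(=O)O | starting material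
17 | (2S,3S)-6-oxo-2-vinyl-3,6-dihydro-2H-pyran-3-yl (2E,4E,6R,11S)-11-[(tert-butyldimethylsilyl)oxy]-4,6-dimethyldodeca-2,4-dienoate (not isolated) | CC(/C=C/C(=O)O[C@H]1C=CC(=O)O[C@H]1C=C)=C\[C@H](C)CCCC[C@H](C)O[Si](C)(C)C(C)(C)C | intermediate
18 | (E)-3-[(2S,3S)-3-{[(2E,4E,6R,11S)-11-[(tert-butyldimethylsilyl)oxy]-4,6-dimethyldodeca-2,4-dienoyl]oxy}-6-oxo-3,6-dihydro-2H-pyran-2-yl]prop-2-enoic acid | CC(/C=C/C(=O)O[C@H]1C=CC(=O)O[C@H]1/C=C/C(=O)O)=C\[C@H](C)CCCC[C@H](C)O[Si](C)(C)C(C)(C)C | intermediate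
19 | (E)-3-[(2S,3S)-3-{[(2E,4E,6R,11S)-11-hydroxy-4,6-dimethyldodeca-2,4-dienoyl]oxy}-6-oxo-3,6-dihydro-2H-pyran-2-yl]prop-2-enoic acid | CC(/C=C/C(=O)O[C@H]1C=CC(=O)O[C@H]1/C=C/C(=O)O)=C\[C@H](C)CCCC[C@H](C)O | target

**Totals**

Total steps: 10. Longest linear sequence: 7 steps (1 → 3 → 4 → 10 → 11 → 15 → 18 → 19; the branch from 5 is equally long).

**Three steps most likely to fail, each with a fallback**

Step 5 (key coupling). The dienyl bromide is outside the established allylic chloride scope. The risks are coupling at C2 or C4 instead of C6, lower enantioselectivity, and radical dimerisation. The fallback sets out from 9 and returns at 10. 9 is coupled under the same nickel/pybox conditions with racemic methyl (E)-4-chloro-2-methylpent-2-enoate F4, a γ-chloro enoate of the substrate class closest to the established reaction. F4 is made in one step by Wittig olefination of racemic 2-chloropropanal with methyl 2-(triphenylphosphoranylidene)propanoate. The coupling gives methyl (2E,4R,9S)-9-[(tert-butyldimethylsilyl)oxy]-2,4-dimethyldec-2-enoate F5. Reduction with i-Bu2AlH (CH2Cl2, −78 °C) gives (2E,4R,9S)-9-[(tert-butyldimethylsilyl)oxy]-2,4-dimethyldec-2-en-1-ol F6, and MnO2 (CH2Cl2, rt) gives (2E,4R,9S)-9-[(tert-butyldimethylsilyl)oxy]-2,4-dimethyldec-2-enal F7. Doebner–Knoevenagel condensation of F7 with 2, as in step 1, then gives 10. This costs three extra steps but keeps the radical, enantioconvergent construction of the same stereocentre.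

Step 2 (Wohl–Ziegler bromination). The risks are bromination of the C4 methyl group, loss of HBr to a triene, and instability of the secondary dienyl bromide. The fallback sets out from 1 and returns at 10; it installs the leaving group by polar γ-halogenation before chain extension. 1 is converted with TBSOTf/Et3N (CH2Cl2, 0 °C) into the silyl dienol ether tert-butyl(dimethyl){[(1E,3E)-2-methylpenta-1,3-dien-1-yl]oxy}silane F1 (the enol ether geometry is inconsequential). NCS (THF, −78 to 0 °C) chlorinates F1 at the γ-carbon to give racemic (E)-4-chloro-2-methylpent-2-enal F2. Horner–Wadsworth–Emmons olefination with trimethyl phosphonoacetate (LiCl, i-Pr2NEt, MeCN, 0 °C) gives racemic methyl (2E,4E)-6-chloro-4-methylhepta-2,4-dienoate F3. This secondary allylic chloride takes the place of 4 in step 5 and delivers 10.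

Step 9 (RCM then cross-metathesis). The risks are slow cross-metathesis of the hindered, oxygen-flanked vinyl group with acrylic acid, and partial butenolide formation. The fallback sets out from 14 and returns at 19; ring closure and side-chain metathesis are done on the small fragment before the acid is attached. RCM of 14 (second-generation Grubbs catalyst RuCl2(H2IMes)(PCy3)(=CHPh), CH2Cl2, 40 °C) gives (5S,6S)-5-hydroxy-6-vinyl-5,6-dihydro-2H-pyran-2-one F8. Cross-metathesis of F8 with tert-butyl acrylate (second-generation Hoveyda–Grubbs catalyst RuCl2(H2IMes)(=CH-C6H4-2-OiPr), CH2Cl2, 40 °C), where the free hydroxyl assists and no dienoate is present, gives tert-butyl (E)-3-[(2S,3S)-3-hydroxy-6-oxo-3,6-dihydro-2H-pyran-2-yl]prop-2-enoate F9. Esterification of F9 with 11 (DIC, DMAP, CH2Cl2) gives tert-butyl (E)-3-[(2S,3S)-3-{[(2E,4E,6R,11S)-11-[(tert-butyldimethylsilyl)oxy]-4,6-dimethyldodeca-2,4-dienoyl]oxy}-6-oxo-3,6-dihydro-2H-pyran-2-yl]prop-2-enoate F10. TFA/CH2Cl2/H2O (9:9:1, 0 °C to rt) removes the tert-butyl ester and the silyl ether together and gives 19.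

**Further compounds**

F1 | step 2 | tert-butyl(dimethyl){[(1E,3E)-2-methylpenta-1,3-dien-1-yl]oxy}silane | C/C=C/C(C)=C/O[Si](C)(C)C(C)(C)C
F2 | step 2 | racemic (E)-4-chloro-2-methylpent-2-enal | CC(Cl)/C=C(\C)C=O
F3 | step 2 | racemic methyl (2E,4E)-6-chloro-4-methylhepta-2,4-dienoate | CC(Cl)/C=C(C)/C=C/C(=O)OC
F4 | step 5 | racemic methyl (E)-4-chloro-2-methylpent-2-enoate | CC(Cl)/C=C(\C)C(=O)OC
F5 | step 5 | methyl (2E,4R,9S)-9-[(tert-butyldimethylsilyl)oxy]-2,4-dimethyldec-2-enoate | COC(=O)/C(C)=C/[C@H](C)CCCC[C@H](C)O[Si](C)(C)C(C)(C)C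
F6 | step 5 | (2E,4R,9S)-9-[(tert-butyldimethylsilyl)oxy]-2,4-dimethyldec-2-en-1-ol | OC/C(C)=C/[C@H](C)CCCC[C@H](C)O[Si](C)(C)C(C)(C)C
F7 | step 5 | (2E,4R,9S)-9-[(tert-butyldimethylsilyl)oxy]-2,4-dimethyldec-2-enal | O=C/C(C)=C/[C@H](C)CCCC[C@H](C)O[Si](C)(C)C(C)(C)C
F8 | step 9 | (5S,6S)-5-hydroxy-6-vinyl-5,6-dihydro-2H-pyran-2-one | O[C@H]1C=CC(=O)O[C@H]1C=C
F9 | step 9 | tert-butyl (E)-3-[(2S,3S)-3-hydroxy-6-oxo-3,6-dihydro-2H-pyran-2-yl]prop-2-enoate | O[C@H]1C=CC(=O)O[C@H]1/C=C/C(=O)OC(C)(C)C
F10 | step 9 | tert-butyl (E)-3-[(2S,3S)-3-{[(2E,4E,6R,11S)-11-[(tert-butyldimethylsilyl)oxy]-4,6-dimethyldodeca-2,4-dienoyl]oxy}-6-oxo-3,6-dihydro-2H-pyran-2-yl]prop-2-enoate | CC(/C=C/C(=O)O[C@H]1C=CC(=O)O[C@H]1/C=C/C(=O)OC(C)(C)C)=C\[C@H](C)CCCC[C@H](C)O[Si](C)(C)C(C)(C)C
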